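Ring A of the target, the cyclohexa-1,3-diene C2=C3–C4=C4a flanked by the sp3 carbons C8a and C1 (decalin locants, C1 bearing the side chain), is the retron of an alkyne–alkyne–alkene [2+2+2] cycloaddition. One rhodium-catalysed cyclization of a doubly tethered yne–ene–yne forms C3–C4, C4a–C8a and C1–C2, closing rings A and B together. The precursor is a cis-2,5-disubstituted 2-alkoxy-5,6-dihydro-2H-pyran: its ring alkene becomes C8a–C1, its acetal carbon the first side-chain carbon, its O–CH2 the later C8 methyl group, and its exocyclic oxygen the later acetonyl ketone. The temporary ring enforces the all-cis C8/C8a/C1 array.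

Key step: step 13

Remark: core locants are C1 (side chain), C2 (acetonyl), C3 (methyl), C4, C4a, C5, C6 (methyl), C7 (ketone), C8 (methyl), C8a; compounds 7 and 16 are taken as purchasable.

Step 1
Reactants: 1 (R)-4-benzyl-3-propanoyl-1,3-oxazolidin-2-one; 2 3-bromo-1-(trimethylsilyl)prop-1-yne
Product: 4 (R)-4-benzyl-3-[(2S)-2-methyl-5-(trimethylsilyl)pent-4-ynoyl]-1,3-oxazolidin-2-one, via sodium Z-enolate 3 (not isolated)
Conditions: NaN(SiMe3)2, THF, −78 °C; then 2, −78 to −40 °C
Reagents that add atoms: none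
Why: Evans asymmetric alkylation, in which the chelated Z-enolate should be alkylated on the face away from the benzyl group, setting the later C6 methyl stereocentre as (S).

Step 2
Reactants: 4 (R)-4-benzyl-3-[(2S)-2-methyl-5-(trimethylsilyl)pent-4-ynoyl]-1,3-oxazolidin-2-one
Product: 5 (2S)-2-methyl-5-(trimethylsilyl)pent-4-yn-1-ol
Conditions: LiBH4, MeOH (1 equiv), Et2O, 0 °C
Reagents that add atoms: none
Why: Reductive cleavage of the N-acyl oxazolidinone by borohydride should give the primary alcohol without touching the stereocentre and return the auxiliary.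

Step 3
Reactants: 5 (2S)-2-methyl-5-(trimethylsilyl)pent-4-yn-1-ol
Product: 6 (2S)-2-methyl-5-(trimethylsilyl)pent-4-ynal
Conditions: Dess–Martin periodinane, NaHCO3, CH2Cl2, 0 °C to rt; used at once
Reagents that add atoms: none
Why: Buffered Dess–Martin oxidation should give the α-branched aldehyde with minimal epimerization.

Step 4
Reactants: 6 (2S)-2-methyl-5-(trimethylsilyl)pent-4-ynal; 7 (R)-4-benzyl-3-[(2E)-but-2-enoyl]-1,3-oxazolidin-2-one
Product: 9 (R)-4-benzyl-3-[(2R,3S,4S)-2-ethenyl-3-hydroxy-4-methyl-7-(trimethylsilyl)hept-6-ynoyl]-1,3-oxazolidin-2-one, via dibutylboron dienolate 8 (not isolated)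
Conditions: Bu2BOTf, Et3N, CH2Cl2, −78 to 0 °C; then 6, −78 to 0 °C; pH 7 buffer, MeOH, H2O2
Reagents that add atoms: none
Why: Evans syn-aldol reaction of the crotonyl imide, whose Z-boron dienolate should react at its α-carbon through a Zimmerman–Traxler chair under auxiliary control, setting the later C8 carbon (with its vinyl and acyl arms) and the temporary carbinol centre syn to each other.

Step 5
Reactants: 9 (R)-4-benzyl-3-[(2R,3S,4S)-2-ethenyl-3-hydroxy-4-methyl-7-(trimethylsilyl)hept-6-ynoyl]-1,3-oxazolidin-2-one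
Product: 10 3-O-tert-butyldimethylsilyl ether of 9
Conditions: TBSOTf, 2,6-lutidine, CH2Cl2, −78 to 0 °C
Reagents that add atoms: tert-butyldimethylsilyl trifluoromethanesulfonate, CC(C)(C)[Si](C)(C)OS(=O)(=O)C(F)(F)F
Why: Silylation with the silyl triflate should protect the hindered secondary alcohol (the later C7 oxygen) for the hydride, acid and olefination steps that follow.

Step 6
Reactants: 10 3-O-tert-butyldimethylsilyl ether of 9
Product: 11 (2S,3S,4S)-3-[(tert-butyldimethylsilyl)oxy]-2-ethenyl-4-methyl-7-(trimethylsilyl)hept-6-yn-1-ol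
Conditions: LiBH4, MeOH (1 equiv), THF, 0 °C
Reagents that add atoms: none
Why: Borohydride reduction of the imide should release the auxiliary and give the primary alcohol whose carbon later becomes the C8 methyl group.

Step 7
Reactants: 11 (2S,3S,4S)-3-[(tert-butyldimethylsilyl)oxy]-2-ethenyl-4-methyl-7-(trimethylsilyl)hept-6-yn-1-ol
Product: 12 prop-2-enoate (acrylate) ester of 11
Conditions: acryloyl chloride, Et3N, CH2Cl2, −20 to 0 °C
Reagents that add atoms: acryloyl chloride, C=CC(=O)Cl
Why: O-Acylation of the primary alcohol should install the two carbons that become C1 and the first side-chain carbon.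

Step 8
Reactants: 12 prop-2-enoate (acrylate) ester of 11
Product: 13 (5S)-5-[(1S,2S)-1-[(tert-butyldimethylsilyl)oxy]-2-methyl-5-(trimethylsilyl)pent-4-yn-1-yl]-5,6-dihydro-2H-pyran-2-one
Conditions: second-generation Grubbs catalyst RuCl2(=CHPh)(SIMes)(PCy3) (5 mol%), CH2Cl2 (5 mM), 40 °C
Reagents that add atoms: none
Why: Ring-closing metathesis of the acrylate with the vinyl group should close the unsaturated δ-lactone, fixing the later C8a–C1 alkene as cis inside a ring, while the silyl-capped alkyne stays out of the metathesis.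

Step 9
Reactants: 13 (5S)-5-[(1S,2S)-1-[(tert-butyldimethylsilyl)oxy]-2-methyl-5-(trimethylsilyl)pent-4-yn-1-yl]-5,6-dihydro-2H-pyran-2-one
Product: 14 the corresponding lactol (5-substituted 5,6-dihydro-2H-pyran-2-ol; anomeric mixture)
Conditions: i-Bu2AlH (1.1 equiv), CH2Cl2, −78 °C; Rochelle salt
Reagents that add atoms: none
Why: Half-reduction of the lactone with the aluminium hydride at −78 °C should stop at the lactol oxidation level.

Step 10
Reactants: 15 (S)-2-methyloxirane; 16 prop-1-yn-1-yllithium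
Product: 17 (2S)-hex-4-yn-2-ol
Conditions: THF–DMPU, −78 °C to rt; aq NH4Cl
Reagents that add atoms: none
Why: SN2 ring opening of the epoxide at its terminal carbon by the alkynyllithium should give the homopropargylic alcohol with the stereocentre untouched.

Step 11
Reactants: 14 lactol (anomeric mixture); 17 (2S)-hex-4-yn-2-ol
Product: 18 (2R,5S)-2-[(2S)-hex-4-yn-2-yloxy]-5-[(1S,2S)-1-[(tert-butyldimethylsilyl)oxy]-2-methyl-5-(trimethylsilyl)pent-4-yn-1-yl]-5,6-dihydro-2H-pyran (2,5-cis)
Conditions: 17 (3 equiv), PPTS (10 mol%), 4 Å molecular sieves, CH2Cl2, rt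
Reagents that add atoms: none
Why: Acid-catalysed acetal exchange of the allylic lactol under thermodynamic control should favour the anomer with the alkoxy group pseudo-axial (anomeric effect) and cis to the pseudo-equatorial C5 arm, so both alkyne tethers sit on one face of the ring alkene.

Step 12
Reactants: 18 silyl-capped acetal
Product: 19 (2R,5S)-2-[(2S)-hex-4-yn-2-yloxy]-5-[(1S,2S)-1-[(tert-butyldimethylsilyl)oxy]-2-methylpent-4-yn-1-yl]-5,6-dihydro-2H-pyran
Conditions: K2CO3 (cat.), MeOH, rt
Reagents that add atoms: none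
Why: Base-catalysed methanolysis (protodesilylation) should remove only the alkynyl silyl group, since the acetal and the silyl ether are stable to carbonate.

Step 13
Reactants: 19 yne–ene–yne acetal
Product: 20 tetracyclic bis-acetal containing rings A and B, the original oxane and a second oxane from the tether (H-8, H-8a and H-1 all cis)
Conditions: [Rh(cod)2]BF4 (10 mol%), rac-BINAP (10 mol%), H2 pre-activation then Ar, (CH2Cl)2 (5 mM), 60 °C
Reagents that add atoms: none
Why: Cationic monovalent rhodium should join the terminal alkyne of the arm to the ring alkene by oxidative cyclization (C4a–C8a bond), insert the tethered 2-alkyne (C1–C2 bond) and close the diene by reductive elimination (C3–C4 bond). The closest known reaction type is the rhodium-catalysed intramolecular [2+2+2] cycloaddition of yne–ene–yne substrates to tricyclic cyclohexa-1,3-dienes. Ring B closes by exo attack of the tethered alkyne on the adjacent ring alkene carbon, ring A arises as the [2+2+2] cyclohexadiene, and the tether oxane closes in the same mode from the acetal side. The new stereocentre C8a is controlled by the arm on the neighbouring allylic carbon, which can reach only its own face of the ring alkene (cis fusion, H-8 and H-8a cis), and C1 by suprafacial delivery of both carbons to the cis alkene at one metal centre (H-8a and H-1 cis). Regioselectivity (methyl-bearing alkyne carbon to C4) and face selectivity are secured by the two tethers and the 2,5-cis substitution, and intermolecular alkyne coupling is suppressed by high dilution.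

Step 14
Reactants: 20 tetracyclic bis-acetal
Product: 21 hydroxy lactol (2-hydroxyoxane fused to ring B, free secondary alcohol on the C2 side chain; anomeric mixture)
Conditions: AcOH–THF–H2O (3:1:1), 40 °C
Reagents that add atoms: water, O
Why: Acetal hydrolysis under mild aqueous acid should unveil the side-chain aldehyde as its lactol and free the secondary hydroxyl, while the hindered secondary silyl ether survives.

Step 15
Reactants: 21 hydroxy lactol
Product: 23 (E)-2-methylpropenal (enal) at C1 with free CH2OH at C8, via open hydroxy aldehyde 22 (not isolated)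
Conditions: Ph3P=C(CH3)CHO (3 equiv), toluene, 90 °C
Reagents that add atoms: 2-(triphenylphosphoranylidene)propanal, CC(C=O)=P(c1ccccc1)(c1ccccc1)c1ccccc1
Why: Wittig reaction of the open aldehyde tautomer with the stabilized formyl ylide should give the (E)-trisubstituted enal under neutral conditions.

Step 16
Reactants: 23 enal
Product: 24 ethyl (2E,4E)-2,4-dimethylpenta-2,4-dienoate attached at C1 (dienoate diol)
Conditions: Ph3P=C(CH3)CO2Et (2 equiv), toluene, 80 °C
Reagents that add atoms: ethyl 2-(triphenylphosphoranylidene)propanoate, CCOC(=O)C(C)=P(c1ccccc1)(c1ccccc1)c1ccccc1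
Why: A second Wittig reaction with the stabilized ester ylide should extend the chain to the (E,E)-dienoate.

Step 17
Reactants: 24 dienoate diol
Product: 25 primary 4-methylbenzenesulfonate (tosylate) of 24
Conditions: TsCl (1.2 equiv), pyridine, CH2Cl2, 0 °C
Reagents that add atoms: 4-methylbenzenesulfonyl chloride, Cc1ccc(cc1)S(Cl)(=O)=O
Why: Sulfonylation should take place at the primary hydroxyl in preference to the less reactive secondary one, preparing the deoxygenation.

Step 18
Reactants: 25 primary tosylate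
Product: 26 (2E,4E)-dienol with the C8 methyl group in place
Conditions: LiEt3BH (excess), THF, 0 °C to rt
Reagents that add atoms: none
Why: Hydride reduction should displace the primary tosylate (giving the C8 methyl group) and reduce the ester 1,2 to the allylic alcohol in one operation.

Step 19
Reactants: 26 dienol
Product: 27 (2S,3S)-2,3-epoxy alcohol (epoxide on the alkene next to CH2OH)
Conditions: Ti(OiPr)4, L-(+)-diethyl tartrate, t-BuOOH, 4 Å molecular sieves, CH2Cl2, −25 °C
Reagents that add atoms: tert-butyl hydroperoxide, CC(C)(C)OO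
Why: Sharpless asymmetric epoxidation should oxidize only the allylic alcohol alkene, and the L-(+)-tartrate should deliver oxygen to the face that gives the (2S,3S)-epoxide, which sets both epoxide stereocentres of the target.

Step 20
Reactants: 27 epoxy alcohol
Product: 28 epoxy aldehyde (secondary alcohol untouched)
Conditions: TEMPO (10 mol%), PhI(OAc)2 (1.2 equiv), CH2Cl2, rt
Reagents that add atoms: none
Why: Nitroxyl-catalysed oxidation should be selective for the primary alcohol, and the α-quaternary epoxy aldehyde cannot epimerize.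

Step 21
Reactants: 28 epoxy aldehyde
Product: 29 2-(trimethylsilyl)ethyl (E)-enoate
Conditions: Ph3P=CHCO2CH2CH2SiMe3, CH2Cl2, rt
Reagents that add atoms: 2-(trimethylsilyl)ethyl (triphenylphosphoranylidene)acetate, C[Si](C)(C)CCOC(=O)C=P(c1ccccc1)(c1ccccc1)c1ccccc1
Why: Wittig reaction with the stabilized ylide should give the (E)-enoate as a fluoride-labile ester.

Step 22
Reactants: 29 silyl-protected ester
Product: 30 dihydroxy acid (C7 carbinol, side-chain carbinol, free carboxylic acid)
Conditions: Bu4NF (excess), THF, 0 to 40 °C; aq NH4Cl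
Reagents that add atoms: none
Why: Fluoride-mediated desilylation should cleave the silyl ether and, by β-elimination, the 2-(trimethylsilyl)ethyl ester, with no ketone yet present that could epimerize.

Step 23
Reactants: 30 dihydroxy acid
Product: 31 target acid CNP0214881.1
Conditions: Dess–Martin periodinane (3 equiv), NaHCO3, CH2Cl2, 0 °C to rt
Reagents that add atoms: none
Why: Dess–Martin oxidation of both secondary alcohols under buffered, non-basic conditions should form the two ketones last, so the epimerizable C6 and C8 centres and the β,γ-unsaturated ketone never meet base.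

Compound list
1 | (R)-4-benzyl-3-propanoyl-1,3-oxazolidin-2-one | CCC(=O)N1C(=O)OC[C@H]1Cc1ccccc1 | starting material
2 | 3-bromo-1-(trimethylsilyl)prop-1-yne | C[Si](C)(C)C#CCBr | starting material
3 | sodium Z-enolate of 1 | C/C=C(\[O-])N1C(=O)OC[C@H]1Cc1ccccc1.[Na+] | intermediate (not isolated)
4 | (R)-4-benzyl-3-[(2S)-2-methyl-5-(trimethylsilyl)pent-4-ynoyl]-1,3-oxazolidin-2-one | C[Si](C)(C)C#CC[C@H](C)C(=O)N1C(=O)OC[C@H]1Cc1ccccc1 | intermediate
5 | (2S)-2-methyl-5-(trimethylsilyl)pent-4-yn-1-ol | C[Si](C)(C)C#CC[C@H](C)CO | intermediate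
6 | (2S)-2-methyl-5-(trimethylsilyl)pent-4-ynal | C[Si](C)(C)C#CC[C@H](C)C=O | intermediate
7 | (R)-4-benzyl-3-[(2E)-but-2-enoyl]-1,3-oxazolidin-2-one | C/C=C/C(=O)N1C(=O)OC[C@H]1Cc1ccccc1 | starting material
8 | dibutylboron Z-dienolate of 7 | C=C/C=C(\OB(CCCC)CCCC)N1C(=O)OC[C@H]1Cc1ccccc1 | intermediate (not isolated)
9 | (R)-4-benzyl-3-[(2R,3S,4S)-2-ethenyl-3-hydroxy-4-methyl-7-(trimethylsilyl)hept-6-ynoyl]-1,3-oxazolidin-2-one | C[Si](C)(C)C#CC[C@H](C)[C@H](O)[C@@H](C=C)C(=O)N1C(=O)OC[C@H]1Cc1ccccc1 | intermediate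
10 | 3-O-tert-butyldimethylsilyl ether of 9 | C[Si](C)(C)C#CC[C@H](C)[C@H](O[Si](C)(C)C(C)(C)C)[C@@H](C=C)C(=O)N1C(=O)OC[C@H]1Cc1ccccc1 | intermediate
11 | (2S,3S,4S)-3-[(tert-butyldimethylsilyl)oxy]-2-ethenyl-4-methyl-7-(trimethylsilyl)hept-6-yn-1-ol | C[Si](C)(C)C#CC[C@H](C)[C@H](O[Si](C)(C)C(C)(C)C)[C@@H](C=C)CO | intermediate
12 | prop-2-enoate ester of 11 | C[Si](C)(C)C#CC[C@H](C)[C@H](O[Si](C)(C)C(C)(C)C)[C@@H](C=C)COC(=O)C=C | intermediate
13 | (5S)-5-[(1S,2S)-1-[(tert-butyldimethylsilyl)oxy]-2-methyl-5-(trimethylsilyl)pent-4-yn-1-yl]-5,6-dihydro-2H-pyran-2-one | C[Si](C)(C)C#CC[C@H](C)[C@H](O[Si](C)(C)C(C)(C)C)[C@@H]1COC(=O)C=C1 | intermediate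
14 | lactol of 13 (anomeric mixture) | C[Si](C)(C)C#CC[C@H](C)[C@H](O[Si](C)(C)C(C)(C)C)[C@@H]1COC(O)C=C1 | intermediate
15 | (S)-2-methyloxirane | C[C@H]1CO1 | starting material
16 | prop-1-yn-1-yllithium | [Li]C#CC | starting material
17 | (2S)-hex-4-yn-2-ol | C[C@H](O)CC#CC | intermediate
18 | (2R,5S)-2-[(2S)-hex-4-yn-2-yloxy]-5-[(1S,2S)-1-[(tert-butyldimethylsilyl)oxy]-2-methyl-5-(trimethylsilyl)pent-4-yn-1-yl]-5,6-dihydro-2H-pyran | C[Si](C)(C)C#CC[C@H](C)[C@H](O[Si](C)(C)C(C)(C)C)[C@@H]1CO[C@H](O[C@@H](C)CC#CC)C=C1 | intermediate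
19 | (2R,5S)-2-[(2S)-hex-4-yn-2-yloxy]-5-[(1S,2S)-1-[(tert-butyldimethylsilyl)oxy]-2-methylpent-4-yn-1-yl]-5,6-dihydro-2H-pyran | C#CC[C@H](C)[C@H](O[Si](C)(C)C(C)(C)C)[C@@H]1CO[C@H](O[C@@H](C)CC#CC)C=C1 | intermediate
20 | tetracyclic bis-acetal (rings A and B plus two oxanes sharing the acetal carbon) | C[C@H]1CC2=C(C)C=C3C[C@H](C)[C@H](O[Si](C)(C)C(C)(C)C)[C@@H]4CO[C@H](O1)[C@H]2[C@H]34 | intermediate
21 | hydroxy lactol from 20 (anomeric mixture) | C[C@H](O)CC1=C(C)C=C2C[C@H](C)[C@H](O[Si](C)(C)C(C)(C)C)[C@@H]3COC(O)[C@H]1[C@H]23 | intermediate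
22 | open hydroxy aldehyde tautomer of 21 | C[C@H](O)CC1=C(C)C=C2C[C@H](C)[C@H](O[Si](C)(C)C(C)(C)C)[C@H](CO)[C@@H]2[C@@H]1C=O | intermediate (not isolated)
23 | (E)-enal with C8 hydroxymethyl group | C[C@H](O)CC1=C(C)C=C2C[C@H](C)[C@H](O[Si](C)(C)C(C)(C)C)[C@H](CO)[C@@H]2[C@@H]1/C=C(\C)C=O | intermediate
24 | ethyl (E,E)-dienoate diol | C[C@H](O)CC1=C(C)C=C2C[C@H](C)[C@H](O[Si](C)(C)C(C)(C)C)[C@H](CO)[C@@H]2[C@@H]1/C=C(\C)/C=C(\C)C(=O)OCC | intermediate
25 | primary tosylate of 24 | C[C@H](O)CC1=C(C)C=C2C[C@H](C)[C@H](O[Si](C)(C)C(C)(C)C)[C@H](COS(=O)(=O)c3ccc(C)cc3)[C@@H]2[C@@H]1/C=C(\C)/C=C(\C)C(=O)OCC | intermediate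
26 | (E,E)-dienol with C8 methyl group | C[C@H](O)CC1=C(C)C=C2C[C@H](C)[C@H](O[Si](C)(C)C(C)(C)C)[C@H](C)[C@@H]2[C@@H]1/C=C(\C)/C=C(\C)CO | intermediate
27 | (2S,3S)-epoxy alcohol | C[C@H](O)CC1=C(C)C=C2C[C@H](C)[C@H](O[Si](C)(C)C(C)(C)C)[C@H](C)[C@@H]2[C@@H]1/C=C(\C)[C@@H]1O[C@@]1(C)CO | intermediate
28 | epoxy aldehyde | C[C@H](O)CC1=C(C)C=C2C[C@H](C)[C@H](O[Si](C)(C)C(C)(C)C)[C@H](C)[C@@H]2[C@@H]1/C=C(\C)[C@@H]1O[C@@]1(C)C=O | intermediate
29 | 2-(trimethylsilyl)ethyl (E)-enoate | C[C@H](O)CC1=C(C)C=C2C[C@H](C)[C@H](O[Si](C)(C)C(C)(C)C)[C@H](C)[C@@H]2[C@@H]1/C=C(\C)[C@@H]1O[C@@]1(C)/C=C/C(=O)OCC[Si](C)(C)C | intermediate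
30 | dihydroxy acid | C[C@H](O)CC1=C(C)C=C2C[C@H](C)[C@H](O)[C@H](C)[C@@H]2[C@@H]1/C=C(\C)[C@@H]1O[C@@]1(C)/C=C/C(=O)O | intermediate
31 | target acid CNP0214881.1 | CC(=O)CC1=C(C)C=C2C[C@H](C)C(=O)[C@H](C)[C@@H]2[C@@H]1/C=C(\C)[C@@H]1O[C@@]1(C)/C=C/C(=O)O | target

Total step count: 23. Longest linear sequence: 22 steps (steps 1–9 and 11–23; step 10 is a one-step side branch).

Steps most likely to fail

Step 13. The catalytic cycle may stall after the first ring closure, because closing ring B places the C6 and C8 substituents on the same face and costs strain, and the terminal alkyne may then be lost to intermolecular oligomerization. The fallback sets out from 19 and uses a stoichiometric cobalt-mediated [2+2+2] cocyclization (CpCo(CO)2, toluene, reflux, irradiation), which should stop at the stable cobalt–diene complex F1. Oxidative demetalation of F1 with CuCl2·2H2O and Et3N in MeCN at 0 °C should then release 20, where the route is rejoined.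

Step 15. Olefination of the hindered lactol by the weakly nucleophilic formyl ylide may be slow. The open β,γ-unsaturated aldehyde could then epimerize at C1, or the freed hydroxyl groups could re-close by oxa-Michael addition. The fallback sets out from 21 and uses the more reactive ester ylide Ph3P=C(CH3)CO2Et (toluene, 80 °C) to give the ethyl enoate F2. Reduction with i-Bu2AlH at −78 °C should give the allylic alcohol F3, and MnO2 should oxidize only that allylic alcohol, returning to 23.

Step 22. Fluoride cleavage of the hindered secondary silyl ether may need forcing, basic conditions under which the vinyl epoxide next to the enoate is opened. The fallback sets out from 26 and removes the silyl ether before the epoxide exists. Bu4NF in THF should give the triol F4. Sharpless epoxidation (Ti(OiPr)4, L-(+)-diethyl tartrate, t-BuOOH) should give the epoxy triol F5, and TEMPO/PhI(OAc)2 the epoxy aldehyde F6. Wittig reaction with Ph3P=CHCO2CH2CH2SiMe3 should give the ester diol F7, and brief Bu4NF treatment at 0 °C, which now only has to cleave the ester, returns to 30.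

Further compounds
F1 | step 13 | (η5-cyclopentadienyl)cobalt η4-complex of diene 20 (monovalent cobalt) | C[C@H]1CC2=C(C)C=C3C[C@H](C)[C@H](O[Si](C)(C)C(C)(C)C)[C@@H]4CO[C@H](O1)[C@H]2[C@H]34.[Co+].c1cc[cH-]c1
F2 | step 15 | ethyl (E)-enoate diol | C[C@H](O)CC1=C(C)C=C2C[C@H](C)[C@H](O[Si](C)(C)C(C)(C)C)[C@H](CO)[C@@H]2[C@@H]1/C=C(\C)C(=O)OCC
F3 | step 15 | (E)-allylic alcohol triol | C[C@H](O)CC1=C(C)C=C2C[C@H](C)[C@H](O[Si](C)(C)C(C)(C)C)[C@H](CO)[C@@H]2[C@@H]1/C=C(\C)CO
F4 | step 22 | desilylated dienol triol | C[C@H](O)CC1=C(C)C=C2C[C@H](C)[C@H](O)[C@H](C)[C@@H]2[C@@H]1/C=C(\C)/C=C(\C)CO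
F5 | step 22 | (2S,3S)-epoxy triol | C[C@H](O)CC1=C(C)C=C2C[C@H](C)[C@H](O)[C@H](C)[C@@H]2[C@@H]1/C=C(\C)[C@@H]1O[C@@]1(C)CO
F6 | step 22 | epoxy aldehyde diol | C[C@H](O)CC1=C(C)C=C2C[C@H](C)[C@H](O)[C@H](C)[C@@H]2[C@@H]1/C=C(\C)[C@@H]1O[C@@]1(C)C=O
F7 | step 22 | 2-(trimethylsilyl)ethyl (E)-enoate diol | C[C@H](O)CC1=C(C)C=C2C[C@H](C)[C@H](O)[C@H](C)[C@@H]2[C@@H]1/C=C(\C)[C@@H]1O[C@@]1(C)/C=C/C(=O)OCC[Si](C)(C)C
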